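## Analysis of the target

The target (20) is an open-chain bis(bibenzyl) with four benzene rings in a row. Ring A is a phenol substituted meta to its hydroxyl, ring B is 1,4-disubstituted, ring C is a phenol carrying the diaryl ether oxygen ortho and a bridge para to its hydroxyl, and ring D is a catechol substituted at C3. Rings A–B and C–D are joined by CH2–CH2 bridges, rings B–C by the ether oxygen. There is no stereocentre and no double bond, so nothing has to be controlled in space and the difficulty is purely regiochemical. The sensitive groups are the four phenolic hydroxyls: the ring D catechol is oxidised to the ortho-quinone as its anion in air, so the closing operations should be acidic or run without oxygen. The two bibenzyl halves look alike but differ in every ring, so symmetry cannot be used. The hard part is to tell four arenes of similar electron richness apart, both when bonds are made and when the oxygens are protected, and to set the 1,2,4-pattern of ring C (OH at C1, ether oxygen at C2, bridge at C4) without ambiguity. The plan rests on the fact that C4 of ring C lies para to the ring C hydroxyl oxygen and meta to the diaryl ether oxygen. Once that hydroxyl is a methyl ether, C4 is where an acylium ion enters a 2-aryloxyanisole, so ring C can come in without a carbon substituent and receive the bridge by C–H substitution.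

## Retrosynthetic reasoning

**20 back to 18 (oxygen protection).** The last bonds cut are the O–CH3 bond on ring C (20 from 19) and, before it, the three O–S bonds of the sulfonate esters on rings A and D (19 from 18). Two kinds of protecting group are needed because they do opposite jobs in the key step: the methyl ether activates ring C, the sulfonates switch rings A and D off. The sulfonates go first under alkali and the methyl ether last under a boron trihalide, so the free catechol finishes in an acidic, non-oxidising medium.

**18 back to 16 (bridge oxidation level).** The CH2 next to ring C in 18 is traced back to the ketone of deoxybenzoin 16. The carbonyl is what an acylation leaves behind. Its removal by silane/acid ionic hydrogenation (through alcohol 17) is helped by the para-methoxy group, which stabilises the benzylic cation.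

**16 back to 9 and 15 (key disconnection).** The bond between C4 of ring C and the carbonyl carbon is cut, giving the three-ring ether 9 and the ring D acid chloride 15. This cut is the most convergent one and needs no handle on ring C. A cut inside the CH2–CH2 bridge would demand a ring C aldehyde that has to be carried through the ether formation and distinguished from the ring B aldehyde. The forward reaction must pick one C–H bond out of four arenes; the methoxy group on ring C and the sulfonates on rings A and D are there to make that choice.

**15 back to 10 (ring D).** Acid chloride 15 comes from acid 14, this from methyl ester 13, and 13 from the dihydroxy ester 12, made from commercial 2,3-dimethoxyphenylacetic acid 10. The methyl ethers of 10 cannot stay, because a 1,2-dimethoxyarene would be more reactive than ring C and the acid chloride would acylate itself. The free ortho-hydroxy acid 11 cannot be sulfonylated directly, because activating its carboxyl group closes the five-membered lactone with the neighbouring phenol. The carboxyl group is therefore held as its methyl ester while the phenols are sulfonylated, and the ester is then cleaved in acid, which the aryl sulfonates tolerate.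

**9 back to 6 and 3 (A–B bridge).** The ethano bridge of 9 is traced to the stilbene 8 and its C=C bond is cut by a Wittig disconnection into phosphonium salt 6 (through ylide 7) and aldehyde 3. The aldehyde is placed on ring B because the same formyl group also activates ring B for the ether formation. Hydrogenation makes the alkene geometry irrelevant.

**3 back to 1 and 2; 6 back to 4.** The diaryl ether C–O bond of 3 is cut on the ring B side, giving guaiacol 1 and 4-fluorobenzaldehyde 2 for a nucleophilic aromatic substitution, so ring C enters as a plain, commercial unit. Phosphonium salt 6 comes from 3-hydroxybenzyl alcohol 4 through the bis-sulfonate 5. One reagent installs both the ring A protecting group and the benzylic leaving group.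

## Alternatives that were turned down

**Alternative 1:** Ring C is not bought but made.
- Disconnection: two C–C bonds of ring C are cut. C1 (hydroxyl), C2 (ether oxygen) and C6 come from the aryloxyacetone A1; C3–C5 with the whole C–D bridge come from the 2-substituted vinamidinium salt A2.
- Forward key step: under KOt-Bu both α-carbons of A1 condense with the two ends of A2, two amine molecules are lost, and the ring aromatises to phenol A3.
- For it: the central carbon of A2 necessarily ends up opposite the former carbonyl carbon, so the bridge is para to the hydroxyl by construction. A2 is symmetrical, so it has no orientation problem. The ring C hydroxyl arrives free, and all other oxygens can be methyl ethers removed in one step.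
- Against it: annulations of this type work best when the central carbon of the vinamidinium unit carries an aryl or acceptor group; A2 carries an alkyl chain. The two α-carbons of A1 differ strongly in acidity, so the sequence may stall after the first condensation. Making A2 under Vilsmeier conditions exposes the dimethoxyphenyl ring to formylation or to cyclisation of the chain onto its own ring.
- Comparison: this route is stronger on regiochemical certainty and on the number of deprotections. The chosen route offers a long-established reaction class, a commercial ring D acid, and its risk in a single substitution step instead of in both the making of A2 and the annulation.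

**Alternative 2:** The ether is made last, by oxidation.
- Disconnection: the bond between the ether oxygen and ring C is cut, giving two bibenzyl phenols, the 2,6-dichlorophenol A4 (rings A and B) and the 2,6-dibromophenol A5 (rings C and D).
- Forward key step: Tl(NO3)3 in methanol (or an anode) oxidises the phenols, the oxygen of A4 adds to a bromine-bearing ortho carbon of oxidised A5, and Zn in acetic acid reduces the adduct with loss of bromide to give A6.
- For it: it is convergent and biomimetic, both halves come from the same kind of olefination/hydrogenation sequence, and the ether is ortho to the ring C hydroxyl by construction.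
- Against it: both phenols are oxidisable, so cross-coupling over homo-coupling depends on the small difference between a dichloro- and a dibromophenol. The method is at its best in ring closures, not between two separate molecules. Four halogens must be put on and three taken off after the coupling. Trivalent thallium is needed in stoichiometric amount, and the acetates may not survive acidic methanol.
- Comparison: it is stronger in convergence and raises no positional question on ring C. The chosen route forms the same ether in its first step from 1 and 2 with no selectivity issue and no halogens to remove, and is shorter.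

**Alternative 3:** A two-carbon linchpin joins rings A and B.
- Disconnection: both aryl–alkyne bonds of the A–B bridge are cut, giving 3-iodoanisole A7, ethynyltrimethylsilane A8 and the ring B iodide A9 that already holds rings B, C and D.
- Forward key step: in one pot A7 couples with A8 under PdCl2(PPh3)2 and CuI, the silyl group is removed in the flask, and the freed alkyne couples with A9 to give diarylalkyne A10. Hydrogenation and one ether cleavage would follow.
- For it: Sonogashira coupling is more dependable than a Friedel–Crafts acylation. Four methyl ethers fall in one step, against two deprotection steps in the chosen route, and no phosphonium waste is formed.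
- Against it: the key step is spent on the easiest bond of the molecule. A9 already contains the diaryl ether, the ring C pattern and the C–D bridge, so the real regiochemical problem is moved into the synthesis of A9, which would be longer than that of 9. The one-pot sequence also loses material to twofold coupling of A7 and to oxidative dimerisation of the alkyne.
- Comparison: it is stronger in the reliability of the key step and in deprotection economy. The chosen route uses its key step on the demanding bond and attaches the bridge to an unfunctionalised ring C.

Key step: step 10

## Route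

Assumption: stilbene 8 is carried on as a mixture of E and Z isomers, since both give 9 on hydrogenation; 1, 2, 4 and 10 are taken as commercial.

Step 1
Reactants: 1 guaiacol (2-methoxyphenol); 2 4-fluorobenzaldehyde
Product: 3 4-(2-methoxyphenoxy)benzaldehyde
Conditions: K2CO3, DMF, 120 °C
Reagents that add atoms: none
Why: Nucleophilic aromatic substitution by addition–elimination; the para-formyl group stabilises the Meisenheimer adduct and fluoride is the best leaving group for this mechanism.

Step 2
Reactants: 4 3-hydroxybenzyl alcohol
Product: 5 3-[(methanesulfonyl)oxy]benzyl methanesulfonate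
Conditions: MsCl (2.2 equiv), Et3N, CH2Cl2, −10 → 0 °C
Reagents that add atoms: methanesulfonyl chloride, CS(=O)(=O)Cl
Why: Sulfonylation of both hydroxyls; the aryl ester is the later deactivating protecting group of ring A and the benzylic ester is the leaving group, kept intact by the low temperature and the electron-poor ring.

Step 3
Reactants: 5 3-[(methanesulfonyl)oxy]benzyl methanesulfonate
Product: 6 {3-[(methanesulfonyl)oxy]benzyl}triphenylphosphonium methanesulfonate
Conditions: PPh3, toluene, 100 °C
Reagents that add atoms: triphenylphosphine, c1ccc(cc1)P(c1ccccc1)c1ccccc1
Why: SN2 quaternisation at the benzylic carbon; the aryl sulfonate does not react with the phosphine and the salt should separate from toluene.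

Step 4
Reactants: 6 {3-[(methanesulfonyl)oxy]benzyl}triphenylphosphonium methanesulfonate; 3 4-(2-methoxyphenoxy)benzaldehyde
Product: 8 3-{2-[4-(2-methoxyphenoxy)phenyl]ethenyl}phenyl methanesulfonate as an E/Z mixture, via phosphorus ylide 7 (not isolated)
Conditions: K2CO3, 18-crown-6 (cat.), CH2Cl2, reflux
Reagents that add atoms: none
Why: Wittig olefination with a semi-stabilised benzylic ylide; carbonate is basic enough for the benzylic phosphonium salt but too weak to deprotonate the methyl group of the aryl methanesulfonate, so the sulfonate should survive.

Step 5
Reactants: 8 3-{2-[4-(2-methoxyphenoxy)phenyl]ethenyl}phenyl methanesulfonate (E/Z mixture)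
Product: 9 3-{2-[4-(2-methoxyphenoxy)phenyl]ethyl}phenyl methanesulfonate
Conditions: H2 (1 atm), 10% Pd/C, EtOAc, rt
Reagents that add atoms: none
Why: Catalytic hydrogenation of the stilbene, on which both isomers converge; the aryl sulfonate, diaryl ether and methyl ether are not hydrogenolysed under neutral conditions.

Step 6
Reactants: 10 2,3-dimethoxyphenylacetic acid
Product: 12 methyl 2,3-dihydroxyphenylacetate, via 2,3-dihydroxyphenylacetic acid 11 (not isolated)
Conditions: BBr3 (4 equiv), CH2Cl2, −78 °C → rt; then MeOH, 0 °C → reflux
Reagents that add atoms: methanol, CO
Why: Lewis-acid cleavage of both aryl methyl ethers, then Fischer esterification by the HBr set free on methanol quench; the excess methanol turns the ortho-hydroxy acid and any of its lactone into the open methyl ester, which is neutralised before concentration.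

Step 7
Reactants: 12 methyl 2,3-dihydroxyphenylacetate
Product: 13 methyl {2,3-bis[(methanesulfonyl)oxy]phenyl}acetate
Conditions: MsCl (2.5 equiv), then Et3N added slowly, CH2Cl2, 0 °C
Reagents that add atoms: methanesulfonyl chloride, CS(=O)(=O)Cl
Why: Sulfonylation of both phenols; with the sulfonyl chloride already present each phenoxide should be trapped faster than it can attack the neighbouring ester.

Step 8
Reactants: 13 methyl {2,3-bis[(methanesulfonyl)oxy]phenyl}acetate
Product: 14 {2,3-bis[(methanesulfonyl)oxy]phenyl}acetic acid
Conditions: 6 M HCl, 1,4-dioxane, reflux
Reagents that add atoms: water, O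
Why: Acid-catalysed ester hydrolysis; aryl methanesulfonates withstand hot aqueous acid, whereas hydroxide would cleave them, so the acidic mode is chosen.

Step 9
Reactants: 14 {2,3-bis[(methanesulfonyl)oxy]phenyl}acetic acid
Product: 15 {2,3-bis[(methanesulfonyl)oxy]phenyl}acetyl chloride
Conditions: (COCl)2, DMF (cat.), CH2Cl2, 0 °C → rt; evaporated and used crude
Reagents that add atoms: oxalyl chloride, O=C(Cl)C(Cl)=O
Why: Acid chloride formation through the Vilsmeier-type chloroiminium catalyst; the by-products are gases and the sulfonates are inert.

Step 10
Reactants: 9 3-{2-[4-(2-methoxyphenoxy)phenyl]ethyl}phenyl methanesulfonate; 15 {2,3-bis[(methanesulfonyl)oxy]phenyl}acetyl chloride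
Product: 16 3-{2-[3-(4-{2-[3-(methanesulfonyloxy)phenyl]ethyl}phenoxy)-4-methoxyphenyl]-2-oxoethyl}-1,2-phenylene dimethanesulfonate
Conditions: SnCl4 (3 equiv), CH2Cl2, −10 °C → rt
Reagents that add atoms: none
Why: SnCl4 ionises 15 to an acylium ion (or its tight chloride complex), which attacks C4 of ring C of 9, para to the methoxy group and meta to the aryloxy oxygen, giving an arenium ion whose charge is carried by the methoxy oxygen; loss of the proton gives the aryl ketone as its SnCl4 complex. This is a Friedel–Crafts acylation of the kind long used to make deoxybenzoins from arylacetyl chlorides and alkoxyarenes. No ring is closed and no stereocentre is formed. The step needs selectivity among four arenes and among the free positions of ring C: the methoxy oxygen is the strongest donor present, the aryloxy oxygen shares its lone pair with two rings and directs more weakly, ring B is open only ortho to that weaker donor, and rings A and D carry electron-withdrawing sulfonyloxy groups, so neither ring A of 9 nor ring D of 15 or of 16 should be acylated and 15 should not condense with itself. The position ortho to the methoxy group is disfavoured by crowding. The new carbonyl group deactivates ring C and so prevents a second acylation. A mild Lewis acid is chosen so that the methyl ether and the sulfonates stay intact, and an excess is used because the sulfonyl and ether oxygens bind it.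

Step 11
Reactants: 16 3-{2-[3-(4-{2-[3-(methanesulfonyloxy)phenyl]ethyl}phenoxy)-4-methoxyphenyl]-2-oxoethyl}-1,2-phenylene dimethanesulfonate
Product: 18 3-{2-[3-(4-{2-[3-(methanesulfonyloxy)phenyl]ethyl}phenoxy)-4-methoxyphenyl]ethyl}-1,2-phenylene dimethanesulfonate, via benzylic alcohol 17 (not isolated)
Conditions: Et3SiH (4 equiv), CF3CO2H, rt → 50 °C
Reagents that add atoms: none
Why: Ionic hydrogenation: the protonated ketone takes hydride from the silane, the alcohol ionises to a benzylic cation stabilised by the para-methoxy group, and a second hydride gives the CH2 group; sulfonates and ethers are inert to the acid.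

Step 12
Reactants: 18 3-{2-[3-(4-{2-[3-(methanesulfonyloxy)phenyl]ethyl}phenoxy)-4-methoxyphenyl]ethyl}-1,2-phenylene dimethanesulfonate
Product: 19 3-[2-(3-{4-[2-(3-hydroxyphenyl)ethyl]phenoxy}-4-methoxyphenyl)ethyl]benzene-1,2-diol
Conditions: KOH (excess), H2O–1,4-dioxane, reflux, argon; then aq. HCl
Reagents that add atoms: none
Why: Alkaline hydrolysis of the three aryl methanesulfonates (attack at sulfur or E1cB loss of sulfene, both release the phenoxide); the medium is water-rich so that no alkylating alkyl sulfonate arises, and oxygen is excluded because of the catecholate.

Step 13
Reactants: 19 3-[2-(3-{4-[2-(3-hydroxyphenyl)ethyl]phenoxy}-4-methoxyphenyl)ethyl]benzene-1,2-diol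
Product: 20 3-[2-(4-hydroxy-3-{4-[2-(3-hydroxyphenyl)ethyl]phenoxy}phenyl)ethyl]benzene-1,2-diol (target)
Conditions: BBr3 (6 equiv), CH2Cl2, −78 °C → rt; then H2O
Reagents that add atoms: none
Why: Boron tribromide cleavage of the remaining aryl methyl ether by bromide attack at the methyl group; the diaryl ether is not cleaved and the acidic, non-oxidising medium protects the catechol.

## Compound list

1 | guaiacol (2-methoxyphenol) | COc1ccccc1O | starting material
2 | 4-fluorobenzaldehyde | O=Cc1ccc(F)cc1 | starting material
3 | 4-(2-methoxyphenoxy)benzaldehyde | COc1ccccc1Oc1ccc(C=O)cc1 | intermediate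
4 | 3-hydroxybenzyl alcohol | OCc1cccc(O)c1 | starting material
5 | 3-[(methanesulfonyl)oxy]benzyl methanesulfonate | CS(=O)(=O)OCc1cccc(OS(C)(=O)=O)c1 | intermediate
6 | {3-[(methanesulfonyl)oxy]benzyl}triphenylphosphonium methanesulfonate | CS(=O)(=O)Oc1cccc(C[P+](c2ccccc2)(c2ccccc2)c2ccccc2)c1.CS(=O)(=O)[O-] | intermediate
7 | {3-[(methanesulfonyl)oxy]benzylidene}triphenylphosphorane (ylide, not isolated) | CS(=O)(=O)Oc1cccc(C=P(c2ccccc2)(c2ccccc2)c2ccccc2)c1 | intermediate
8 | 3-{2-[4-(2-methoxyphenoxy)phenyl]ethenyl}phenyl methanesulfonate (E/Z mixture, geometry left open) | COc1ccccc1Oc1ccc(C=Cc2cccc(OS(C)(=O)=O)c2)cc1 | intermediate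
9 | 3-{2-[4-(2-methoxyphenoxy)phenyl]ethyl}phenyl methanesulfonate | CS(=O)(=O)Oc1cccc(CCc2ccc(Oc3ccccc3OC)cc2)c1 | intermediate
10 | 2,3-dimethoxyphenylacetic acid | COc1cccc(CC(=O)O)c1OC | starting material
11 | 2,3-dihydroxyphenylacetic acid (not isolated) | OC(=O)Cc1cccc(O)c1O | intermediate
12 | methyl 2,3-dihydroxyphenylacetate | COC(=O)Cc1cccc(O)c1O | intermediate
13 | methyl {2,3-bis[(methanesulfonyl)oxy]phenyl}acetate | COC(=O)Cc1cccc(OS(C)(=O)=O)c1OS(C)(=O)=O | intermediate
14 | {2,3-bis[(methanesulfonyl)oxy]phenyl}acetic acid | OC(=O)Cc1cccc(OS(C)(=O)=O)c1OS(C)(=O)=O | intermediate
15 | {2,3-bis[(methanesulfonyl)oxy]phenyl}acetyl chloride | CS(=O)(=O)Oc1cccc(CC(Cl)=O)c1OS(C)(=O)=O | intermediate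
16 | 3-{2-[3-(4-{2-[3-(methanesulfonyloxy)phenyl]ethyl}phenoxy)-4-methoxyphenyl]-2-oxoethyl}-1,2-phenylene dimethanesulfonate | CS(=O)(=O)Oc1cccc(CCc2ccc(Oc3cc(C(=O)Cc4cccc(OS(C)(=O)=O)c4OS(C)(=O)=O)ccc3OC)cc2)c1 | intermediate
17 | 3-{2-hydroxy-2-[3-(4-{2-[3-(methanesulfonyloxy)phenyl]ethyl}phenoxy)-4-methoxyphenyl]ethyl}-1,2-phenylene dimethanesulfonate (racemic, not isolated) | CS(=O)(=O)Oc1cccc(CCc2ccc(Oc3cc(C(O)Cc4cccc(OS(C)(=O)=O)c4OS(C)(=O)=O)ccc3OC)cc2)c1 | intermediate
18 | 3-{2-[3-(4-{2-[3-(methanesulfonyloxy)phenyl]ethyl}phenoxy)-4-methoxyphenyl]ethyl}-1,2-phenylene dimethanesulfonate | CS(=O)(=O)Oc1cccc(CCc2ccc(Oc3cc(CCc4cccc(OS(C)(=O)=O)c4OS(C)(=O)=O)ccc3OC)cc2)c1 | intermediate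
19 | 3-[2-(3-{4-[2-(3-hydroxyphenyl)ethyl]phenoxy}-4-methoxyphenyl)ethyl]benzene-1,2-diol | Oc1cccc(CCc2ccc(Oc3cc(CCc4cccc(O)c4O)ccc3OC)cc2)c1 | intermediate
20 | 3-[2-(4-hydroxy-3-{4-[2-(3-hydroxyphenyl)ethyl]phenoxy}phenyl)ethyl]benzene-1,2-diol | Oc1cccc(CCc2ccc(Oc3cc(CCc4cccc(O)c4O)ccc3O)cc2)c1 | target

## Step count and least certain steps

Total: 13 steps. Longest linear sequence: 8 steps (4 → 5 → 6 → 8 → 9 → 16 → 18 → 19 → 20; the ring D branch 10 → 12 → 13 → 14 → 15 → 16 → 18 → 19 → 20 is equally long).

**Step 10 (key step).** Two processes may spoil it. Part of the acylation may go para to the aryloxy oxygen of ring C or onto ring B. The enolisable, electron-poor acid chloride may also be consumed by ketene formation and self-condensation under the Lewis acid before it reaches ring C. The fallback separates the choice of position from the C–C bond formation and sets out from 9. Bromination with NBS in MeCN at 0 °C, a substitution that discriminates between positions more sharply than acylation and whose isomers can be separated on a simple compound, should give 3-{2-[4-(5-bromo-2-methoxyphenoxy)phenyl]ethyl}phenyl methanesulfonate F1. Stannylation with (Bu3Sn)2 and Pd(PPh3)4 in toluene at 110 °C should give 3-(2-{4-[2-methoxy-5-(tributylstannyl)phenoxy]phenyl}ethyl)phenyl methanesulfonate F2. A Stille acylation of F2 with 15 (PdCl2(PPh3)2, CHCl3, 60 °C, under CO to hold back decarbonylation) joins the carbonyl carbon to the tin-bearing carbon and comes back to the route at 16.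

**Step 6.** The ortho-hydroxy ester may close back to the five-membered lactone when the acidic methanol solution is concentrated, or the esterification may stay incomplete, so that mixtures reach the sulfonylation. The fallback changes the order of events and sets out from 10. Fischer esterification (MeOH, H2SO4 cat., reflux) gives methyl 2,3-dimethoxyphenylacetate F3. The ether cleavage is then run on the ester (BBr3, CH2Cl2, −78 → 0 °C) and quenched into cold aqueous NaHCO3. The phenols are thus never set free next to a free carboxyl group or in hot acid, and the sequence comes back at 12.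

**Step 11.** The benzylic cation may alkylate an electron-rich ring of a second molecule (Friedel–Crafts alkylation, oligomers) or lose a proton and stall at the stilbene stage. The fallback avoids a free cation and sets out from 16. NaBH4 in MeOH–THF at 0 °C gives alcohol 17, which is isolated this time, and hydrogenolysis of the benzylic C–O bond over 10% Pd/C under H2 in AcOH comes back at 18. No compound outside the list is made (F0).

**Step 12.** The catecholate may be oxidised in hot alkali if traces of oxygen enter, and the second sulfonate on ring D may be cleaved slowly once the neighbouring oxygen is a phenoxide. The fallback reverses the order and changes the mode of cleavage; it sets out from 18. BBr3 in CH2Cl2 first removes the methyl ether and should give 3-{2-[4-hydroxy-3-(4-{2-[3-(methanesulfonyloxy)phenyl]ethyl}phenoxy)phenyl]ethyl}-1,2-phenylene dimethanesulfonate F4, the sulfonates being stable to the Lewis acid. The three sulfonates are then removed without water or heat by LiN(i-Pr)2 (excess) in THF at −78 → 0 °C under argon, through deprotonation of the S-methyl group and loss of sulfene. Acidic quench comes back to the route at 20.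

## Further compounds

F1 | step 10 | 3-{2-[4-(5-bromo-2-methoxyphenoxy)phenyl]ethyl}phenyl methanesulfonate | COc1ccc(Br)cc1Oc1ccc(CCc2cccc(OS(C)(=O)=O)c2)cc1
F2 | step 10 | 3-(2-{4-[2-methoxy-5-(tributylstannyl)phenoxy]phenyl}ethyl)phenyl methanesulfonate | CCCC[Sn](CCCC)(CCCC)c1ccc(OC)c(Oc2ccc(CCc3cccc(OS(C)(=O)=O)c3)cc2)c1
F3 | step 6 | methyl 2,3-dimethoxyphenylacetate | COC(=O)Cc1cccc(OC)c1OC
F0 | step 11 | none | none
F4 | step 12 | 3-{2-[4-hydroxy-3-(4-{2-[3-(methanesulfonyloxy)phenyl]ethyl}phenoxy)phenyl]ethyl}-1,2-phenylene dimethanesulfonate | CS(=O)(=O)Oc1cccc(CCc2ccc(Oc3cc(CCc4cccc(OS(C)(=O)=O)c4OS(C)(=O)=O)ccc3O)cc2)c1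
A1 | alternative 1 | 1-{4-[2-(3-methoxyphenyl)ethyl]phenoxy}propan-2-one | CC(=O)COc1ccc(CCc2cccc(OC)c2)cc1
A2 | alternative 1 | {2-[2-(2,3-dimethoxyphenyl)ethyl]-3-(dimethylamino)prop-2-en-1-ylidene}dimethylammonium hexafluorophosphate | CN(C)C=C(CCc1cccc(OC)c1OC)C=[N+](C)C.F[P-](F)(F)(F)(F)F
A3 | alternative 1 | 4-[2-(2,3-dimethoxyphenyl)ethyl]-2-{4-[2-(3-methoxyphenyl)ethyl]phenoxy}phenol | COc1cccc(CCc2ccc(Oc3cc(CCc4cccc(OC)c4OC)ccc3O)cc2)c1
A4 | alternative 2 | 3-[2-(3,5-dichloro-4-hydroxyphenyl)ethyl]phenyl acetate | CC(=O)Oc1cccc(CCc2cc(Cl)c(O)c(Cl)c2)c1
A5 | alternative 2 | 3-[2-(3,5-dibromo-4-hydroxyphenyl)ethyl]-1,2-phenylene diacetate | CC(=O)Oc1cccc(CCc2cc(Br)c(O)c(Br)c2)c1OC(C)=O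
A6 | alternative 2 | 3-{2-[3-bromo-5-(4-{2-[3-(acetyloxy)phenyl]ethyl}-2,6-dichlorophenoxy)-4-hydroxyphenyl]ethyl}-1,2-phenylene diacetate | CC(=O)Oc1cccc(CCc2cc(Cl)c(Oc3cc(CCc4cccc(OC(C)=O)c4OC(C)=O)cc(Br)c3O)c(Cl)c2)c1
A7 | alternative 3 | 3-iodoanisole | COc1cccc(I)c1
A8 | alternative 3 | ethynyltrimethylsilane | C[Si](C)(C)C#C
A9 | alternative 3 | 4-[2-(2,3-dimethoxyphenyl)ethyl]-2-(4-iodophenoxy)-1-methoxybenzene | COc1ccc(CCc2cccc(OC)c2OC)cc1Oc1ccc(I)cc1
A10 | alternative 3 | 4-[2-(2,3-dimethoxyphenyl)ethyl]-1-methoxy-2-{4-[(3-methoxyphenyl)ethynyl]phenoxy}benzene | COc1cccc(C#Cc2ccc(Oc3cc(CCc4cccc(OC)c4OC)ccc3OC)cc2)c1
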